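**Strategy.** Everything rests on cutting C1–C2 and C5–C10 of the bicyclo[2.2.2]octenone: the C1(=O)–C10 bridge becomes a nitroalkene (a ketene equivalent) and ring C2–C3=C4–C5–C1'–C2' becomes the s-cis-locked 1,3-diene latent in (R)-carvone. One thermal intramolecular [4+2] reaction then closes the bicyclooctene and the cyclohexane C5–C6–C7–C8–C9–C10 and sets C2, C5, C10 (and C1, later erased by a Nef reaction). The precursor is a carvone-derived cyclohexadiene carrying at C5 an all-trans butyrolactone (C6, C7, C11) whose C7 arm ends in the E-nitroalkene C10=C1; the step exploits the carvone-type diene ring, its C2' stereocentre and the diequatorial trans-lactone tether.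

Key step: step 12

Atom labels: C1 ketone carbon; C2 bridgehead CH; C3=C4(CH3) ring alkene; C5 quaternary bridgehead; C6 lactone OCH; C7 ring-fusion CH; C8 and C9 CH2; C10 quaternary C(CH3); C11 CH(CH3); C12 lactone C=O; C1'H2–C2'H saturated bridge; C3' the =CH2-bearing carbon of the side chain.

Abbreviation: "dienyl" = (5S)-2-methyl-5-(6-methylhepta-1,5-dien-2-yl)cyclohexa-1,3-dien-1-yl (its ring carbon 1 is C5, its ring carbon 5 is C2').

Assumption: in step 6 the ligand enantiomer is assigned by the usual dinuclear-zinc model, taken here as Si-face delivery with (S,S)-ProPhenol; should an MTPA-ester check on the first batch show the opposite sense, (R,R)-ProPhenol is used and nothing else changes.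

Step 1
Reactants: 1 (R)-(−)-carvone
Product: 2 (5R)-5-(3-chloroprop-1-en-2-yl)-2-methylcyclohex-2-en-1-one
Conditions: Ca(OCl)2, CO2 (dry ice), CH2Cl2/H2O, 0 °C
Reagents that add atoms: calcium hypochlorite, [Ca+2].[O-]Cl.[O-]Cl
Why: Ene-type allylic chlorination by hypochlorous acid made in situ should attack only the electron-rich 1,1-disubstituted alkene, not the enone alkene, and leaves the stereocentre untouched.

Step 2
Reactants: 2 allylic chloride; 3 allyltributylstannane
Product: 4 (5R)-5-(hexa-1,5-dien-2-yl)-2-methylcyclohex-2-en-1-one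
Conditions: Pd2(dba)3 (2.5 mol%), PPh3 (10 mol%), THF, 60 °C
Reagents that add atoms: allyltributylstannane 3, C=CC[Sn](CCCC)(CCCC)CCCC
Why: Stille allyl–allyl cross-coupling through a 2-substituted π-allyl complex of divalent palladium whose two termini are equivalent, so no regiochemical question arises, and the neutral stannane leaves the ketone alone.

Step 3
Reactants: 4 terminal diene; 5 2-methylbut-2-ene
Product: 6 (5R)-2-methyl-5-(6-methylhepta-1,5-dien-2-yl)cyclohex-2-en-1-one
Conditions: second-generation Grubbs catalyst RuCl2(=CHPh)(PCy3)(H2IMes) (3 mol%), 2-methylbut-2-ene/CH2Cl2, 40 °C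
Reagents that add atoms: 2-methylbut-2-ene 5, CC=C(C)C
Why: Olefin cross-metathesis should exchange the CH2 terminus of the monosubstituted alkene for isopropylidene, while the 1,1-disubstituted alkene and the enone alkene are too hindered or electron-poor to take part.

Step 4
Reactants: 6 enone
Product: 7 (5S)-2-methyl-5-(6-methylhepta-1,5-dien-2-yl)cyclohexa-1,3-dien-1-yl trifluoromethanesulfonate
Conditions: Tf2O, 2,6-di-tert-butyl-4-methylpyridine, CH2Cl2, 0 °C → rt
Reagents that add atoms: trifluoromethanesulfonic anhydride, O=S(=O)(OS(=O)(=O)C(F)(F)F)C(F)(F)F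
Why: Thermodynamic dienol triflate formation: O-sulfonylation of the enone and loss of a gamma proton from the ring CH2 give the through-conjugated 1,3-dienyl triflate, while the hindered base buffers the acid that could otherwise isomerise the triene; the stereocentre keeps its geometry (its descriptor changes to S only through the priority rules).

Step 5
Reactants: 7 dienyl triflate; 8 carbon monoxide
Product: 9 (5S)-2-methyl-5-(6-methylhepta-1,5-dien-2-yl)cyclohexa-1,3-diene-1-carbaldehyde
Conditions: Pd(PPh3)4 (5 mol%), CO (1 atm), Bu3SnH (1.1 equiv, syringe pump), THF, 50 °C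
Reagents that add atoms: carbon monoxide 8, [C-]#[O+]
Why: Palladium-catalysed reductive carbonylation (formylation) of an alkenyl triflate by oxidative addition to zerovalent palladium, CO insertion and hydride transfer from tin; slow addition of the hydride should suppress direct reduction and keep palladium hydride away from the diene.

Step 6
Reactants: 9 dienal; 10 methyl propiolate
Product: 11 methyl (4S)-4-hydroxy-4-dienylbut-2-ynoate
Conditions: (S,S)-ProPhenol (20 mol%), Ph3P=O (40 mol%), Me2Zn (3 equiv), PhMe, 4 °C; aq NH4Cl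
Reagents that add atoms: methyl propiolate 10, C#CC(=O)OC
Why: Zinc–ProPhenol-catalysed asymmetric alkynylation of an α,β-unsaturated aldehyde, in which the chiral dizinc pocket delivers the zinc alkynylide to the Si face and so sets C6 (S) under catalyst control, the remote C2' centre having no influence.

Step 7
Reactants: 11 hydroxy ynoate
Product: 13 (5S)-5-dienylfuran-2(5H)-one, via Z-hydroxy enoate 12 (not isolated)
Conditions: H2 (1 atm), Pd/CaCO3 (Pb(OAc)2-poisoned), quinoline, EtOAc, rt, stopped at 1 equiv H2; then PPTS (5 mol%), CH2Cl2, rt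
Reagents that add atoms: none
Why: cis-Semihydrogenation of the electron-poor alkyne on poisoned palladium should give the Z-γ-hydroxy enoate, which lactonises with loss of methanol; C6 is not a reacting centre.

Step 8
Reactants: 13 butenolide; 14 2-(2-bromoethyl)-2-methyl-1,3-dioxolane
Product: 17 (4S,5S)-4-[2-(2-methyl-1,3-dioxolan-2-yl)ethyl]-5-dienyloxolan-2-one, via Grignard reagent 15 (not isolated), via silyl ketene acetal 16 (not isolated)
Conditions: 14, Mg, THF, 25 °C; then CuBr·SMe2 (0.2 equiv), TMSCl (2 equiv), 13, THF, −78 °C; aq NH4Cl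
Reagents that add atoms: 2-(2-bromoethyl)-2-methyl-1,3-dioxolane 14, CC1(CCBr)OCCO1
Why: Copper-catalysed conjugate addition of a Grignard reagent to a butenolide, in which the nucleophile enters C7 on the face opposite the C6 dienyl group (the usual 4,5-trans outcome for 5-substituted furan-2(5H)-ones) and the fast silyl-accelerated 1,4-addition should outrun deprotonation at C6.

Step 9
Reactants: 17 lactone; 18 iodomethane
Product: 20 (3S,4S,5S)-3-methyl-4-[2-(2-methyl-1,3-dioxolan-2-yl)ethyl]-5-dienyloxolan-2-one, via lithium enolate 19 (not isolated)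
Conditions: LDA (1.1 equiv), THF, −78 °C; MeI (3 equiv), −78 → −40 °C
Reagents that add atoms: iodomethane 18, CI
Why: Lactone enolate alkylation in which methyl iodide approaches C11 anti to the neighbouring C7 substituent, giving the 3,4-trans (all-trans) lactone, which is also the more stable C11 epimer and therefore safe under the mild bases used later.

Step 10
Reactants: 20 ketal
Product: 21 (3S,4S,5S)-3-methyl-4-(3-oxobutyl)-5-dienyloxolan-2-one
Conditions: PPTS (0.2 equiv), acetone/H2O 10:1, 45 °C
Reagents that add atoms: water, O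
Why: Acid-catalysed hydrolysis of a ketone dioxolane, with an acid weak enough to leave the diene, the 1,1-disubstituted alkene and the lactone untouched.

Step 11
Reactants: 21 methyl ketone; 22 nitromethane
Product: 24 (3S,4S,5S)-3-methyl-4-[(3E)-3-methyl-4-nitrobut-3-en-1-yl]-5-dienyloxolan-2-one, via tertiary nitro alcohol 23 (not isolated)
Conditions: MeNO2 (solvent), DBU (0.3 equiv), 0 °C → rt; AcOH, evaporate; (CF3CO)2O (1.5 equiv), Et3N (3 equiv), CH2Cl2, −20 → 0 °C
Reagents that add atoms: nitromethane 22, C[N+](=O)[O-]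
Why: Henry (nitroaldol) addition to the methyl ketone, then E1cB dehydration of the trifluoroacetate through the nitronate, which can only place the double bond at C10=C1; the E isomer (nitro anti to the longer chain) should prevail, and any Z isomer converges later because C1 becomes a carbonyl.

Step 12
Reactants: 24 dienyl lactone nitroalkene
Product: 25 C1-nitro tetracycle (the skeleton of 27 with H, toward the C3=C4 bridge, and NO2, toward the C1'–C2' bridge, on C1 in place of the ketone)
Conditions: PhMe (5 mM), BHT (0.1 equiv), 120 °C, sealed tube, Ar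
Reagents that add atoms: none
Why: The HOMO of the s-cis-locked diene C2=C3–C4=C5 and the LUMO of the nitroalkene C10=C1 combine in a concerted but asynchronous [4+2] cycloaddition in which the C5–C10 bond to the electrophilic beta carbon runs ahead of C1–C2; the closest known reaction type is the intramolecular Diels–Alder reaction of nitroalkenes, used as ketene equivalents, with cyclohexa-1,3-dienes. The cyclohexane C5–C6–C7–C8–C9–C10 closes in the type-1 (fused) mode through the four-atom tether in a chair, and the bicyclo[2.2.2]octene closes as the bridge laid across C2 and C5 of the diene ring. C2 and C5 are set by the diene face, controlled by the C2' stereocentre, which sends the dienophile anti to its side chain; C10 is set by placing C9 endo under C3=C4, which the C6/C7 trans-lactone enforces because only then are O6 and C11 both equatorial on the forming chair; C1 follows from the E geometry (nitro exo) and is immaterial. The step needs regio-, face- and endo/exo-selectivity at once: the tether fixes the regiochemistry (C10 to the substituted terminus C5), and with the rigid lactone only the anti/endo and the syn/exo arrangements remain, the second being disfavoured by the C2' side chain. Because two adjacent quaternary carbons are formed, high dilution, a radical inhibitor and the lowest workable temperature are used to keep 1,5-hydrogen shifts and aromatisation of the diene behind the cycloaddition.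

Step 13
Reactants: 25 nitro tetracycle
Product: 27 target keto lactone, via potassium nitronate 26 (not isolated)
Conditions: KOtBu (1.05 equiv), THF, 0 °C; then aq TiCl3 (4 equiv), NH4OAc buffer (pH 5–6), THF/H2O, 0 °C → rt
Reagents that add atoms: water, O
Why: Nef reaction in its reductive form: the nitronate is reduced by trivalent titanium to the imine, which hydrolyses to the C1 ketone; the buffered, non-oxidising medium should spare the three alkenes and the lactone, and the bridgehead C2 and quaternary C10 beside the new carbonyl cannot epimerise.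

**Compound list**

1 | (R)-(−)-carvone, (5R)-2-methyl-5-(prop-1-en-2-yl)cyclohex-2-en-1-one | CC1=CC[C@H](CC1=O)C(C)=C | starting material
2 | (5R)-5-(3-chloroprop-1-en-2-yl)-2-methylcyclohex-2-en-1-one | CC1=CC[C@H](CC1=O)C(CCl)=C | intermediate
3 | allyltributylstannane | C=CC[Sn](CCCC)(CCCC)CCCC | starting material
4 | (5R)-5-(hexa-1,5-dien-2-yl)-2-methylcyclohex-2-en-1-one | CC1=CC[C@H](CC1=O)C(CCC=C)=C | intermediate
5 | 2-methylbut-2-ene | CC=C(C)C | starting material
6 | (5R)-2-methyl-5-(6-methylhepta-1,5-dien-2-yl)cyclohex-2-en-1-one | CC1=CC[C@H](CC1=O)C(CCC=C(C)C)=C | intermediate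
7 | (5S)-2-methyl-5-(6-methylhepta-1,5-dien-2-yl)cyclohexa-1,3-dien-1-yl trifluoromethanesulfonate | C=C(CCC=C(C)C)[C@H]1CC(OS(=O)(=O)C(F)(F)F)=C(C)C=C1 | intermediate
8 | carbon monoxide | [C-]#[O+] | starting material
9 | (5S)-2-methyl-5-(6-methylhepta-1,5-dien-2-yl)cyclohexa-1,3-diene-1-carbaldehyde | C=C(CCC=C(C)C)[C@H]1CC(C=O)=C(C)C=C1 | intermediate
10 | methyl propiolate | C#CC(=O)OC | starting material
11 | methyl (4S)-4-hydroxy-4-[(5S)-2-methyl-5-(6-methylhepta-1,5-dien-2-yl)cyclohexa-1,3-dien-1-yl]but-2-ynoate | C=C(CCC=C(C)C)[C@H]1CC(=C(C)C=C1)[C@@H](O)C#CC(=O)OC | intermediate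
12 | methyl (2Z,4S)-4-hydroxy-4-[(5S)-2-methyl-5-(6-methylhepta-1,5-dien-2-yl)cyclohexa-1,3-dien-1-yl]but-2-enoate | C=C(CCC=C(C)C)[C@H]1CC(=C(C)C=C1)[C@@H](O)/C=C\C(=O)OC | intermediate
13 | (5S)-5-[(5S)-2-methyl-5-(6-methylhepta-1,5-dien-2-yl)cyclohexa-1,3-dien-1-yl]furan-2(5H)-one | C=C(CCC=C(C)C)[C@H]1CC(=C(C)C=C1)[C@H]1OC(=O)C=C1 | intermediate
14 | 2-(2-bromoethyl)-2-methyl-1,3-dioxolane | CC1(CCBr)OCCO1 | starting material
15 | [2-(2-methyl-1,3-dioxolan-2-yl)ethyl]magnesium bromide | CC1(CC[Mg]Br)OCCO1 | intermediate
16 | trimethylsilyl ketene acetal of 17, {[(4S,5S)-4-[2-(2-methyl-1,3-dioxolan-2-yl)ethyl]-5-dienyl-4,5-dihydrofuran-2-yl]oxy}trimethylsilane | C=C(CCC=C(C)C)[C@H]1CC(=C(C)C=C1)[C@H]1OC(O[Si](C)(C)C)=C[C@@H]1CCC2(C)OCCO2 | intermediate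
17 | (4S,5S)-4-[2-(2-methyl-1,3-dioxolan-2-yl)ethyl]-5-[(5S)-2-methyl-5-(6-methylhepta-1,5-dien-2-yl)cyclohexa-1,3-dien-1-yl]oxolan-2-one (C6/C7 trans) | C=C(CCC=C(C)C)[C@H]1CC(=C(C)C=C1)[C@H]1OC(=O)C[C@@H]1CCC2(C)OCCO2 | intermediate
18 | iodomethane | CI | starting material
19 | lithium enolate of 17, lithium (4S,5S)-4-[2-(2-methyl-1,3-dioxolan-2-yl)ethyl]-5-dienyl-4,5-dihydrofuran-2-olate | C=C(CCC=C(C)C)[C@H]1CC(=C(C)C=C1)[C@H]1OC(O[Li])=C[C@@H]1CCC2(C)OCCO2 | intermediate
20 | (3S,4S,5S)-3-methyl-4-[2-(2-methyl-1,3-dioxolan-2-yl)ethyl]-5-[(5S)-2-methyl-5-(6-methylhepta-1,5-dien-2-yl)cyclohexa-1,3-dien-1-yl]oxolan-2-one (all-trans) | C=C(CCC=C(C)C)[C@H]1CC(=C(C)C=C1)[C@H]1OC(=O)[C@@H](C)[C@@H]1CCC2(C)OCCO2 | intermediate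
21 | (3S,4S,5S)-3-methyl-4-(3-oxobutyl)-5-[(5S)-2-methyl-5-(6-methylhepta-1,5-dien-2-yl)cyclohexa-1,3-dien-1-yl]oxolan-2-one | C=C(CCC=C(C)C)[C@H]1CC(=C(C)C=C1)[C@H]1OC(=O)[C@@H](C)[C@@H]1CCC(C)=O | intermediate
22 | nitromethane | C[N+](=O)[O-] | starting material
23 | (3S,4S,5S)-4-(3-hydroxy-3-methyl-4-nitrobutyl)-3-methyl-5-dienyloxolan-2-one (both carbinol epimers) | C=C(CCC=C(C)C)[C@H]1CC(=C(C)C=C1)[C@H]1OC(=O)[C@@H](C)[C@@H]1CCC(C)(O)C[N+](=O)[O-] | intermediate
24 | (3S,4S,5S)-3-methyl-4-[(3E)-3-methyl-4-nitrobut-3-en-1-yl]-5-[(5S)-2-methyl-5-(6-methylhepta-1,5-dien-2-yl)cyclohexa-1,3-dien-1-yl]oxolan-2-one | C=C(CCC=C(C)C)[C@H]1CC(=C(C)C=C1)[C@H]1OC(=O)[C@@H](C)[C@@H]1CC/C(C)=C/[N+](=O)[O-] | intermediate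
25 | C1-nitro tetracycle: as 27, with C1 bearing H (toward the C3=C4 bridge) and NO2 (toward the C1'–C2' bridge) | C=C(CCC=C(C)C)[C@H]1C[C@@]23C(C)=C[C@@H]1[C@@H]([N+](=O)[O-])[C@]2(C)CC[C@H]1[C@H](C)C(=O)O[C@@H]13 | intermediate
26 | potassium nitronate of 25 (C1=N(O)O−) | C=C(CCC=C(C)C)[C@H]1C[C@@]23C(C)=C[C@@H]1C(=[N+]([O-])[O-])[C@]2(C)CC[C@H]1[C@H](C)C(=O)O[C@@H]13.[K+] | intermediate
27 | target keto lactone: bicyclo[2.2.2]octenone (bridgeheads C2, C5; bridges C3=C4(CH3), C1'H2–C2'H, C1(=O)–C10(CH3)) fused at C5–C10 to a cyclohexane that carries the trans-fused γ-lactone O–C6/C7–C11(CH3)–C12(=O); the C2' side chain and C9 lie on the side of the C3=C4 bridge, the C10 methyl on the side of the C1'–C2' bridge, H6 and H7 are trans-diaxial, and the C11 methyl is cis to H7 | C=C(CCC=C(C)C)[C@H]1C[C@@]23C(C)=C[C@@H]1C(=O)[C@]2(C)CC[C@H]1[C@H](C)C(=O)O[C@@H]13 | target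

**Count.** Total steps: 13. Longest linear sequence: 13 steps (from 1; all other starting materials are commercial).

**Steps most likely to fail**

Step 12 (intramolecular Diels–Alder). Bond formation between the fully substituted carbons C5 and C10 may be slower than thermal 1,5-hydrogen shifts and aromatisation of the diene, or the dienophile may approach syn to the C2' side chain with the tether exo.

Step 11 (nitroalkene). The nitroaldol equilibrium may lie on the side of ketone 21 (retro-Henry), so that little nitro alcohol 23 is present when the dehydrating agent is added. The fallback sets out from 21. Corey–Chaykovsky methylenation (Me3S+ I−, KHMDS, THF, 0 °C; ylide preformed) should give the terminal epoxide F1. Opening F1 at its CH2 terminus with NaNO2/MgSO4 in MeOH forms the C–N bond irreversibly and should give nitro alcohol 23, which re-enters step 11 at the dehydration stage.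

Step 4 (dienyl triflate). Proton loss may occur from the alpha' methylene (C1') instead of the gamma methylene (C2), giving the cross-conjugated 2-triflyloxy diene, or acid may shift the C3'=CH2 bond and aromatise the ring. The fallback sets out from enone 6. TMSCl/NaI/Et3N in MeCN (thermodynamic silylation) should give the through-conjugated trimethylsilyl dienol ether F2, which is purified. MeLi (THF, 0 °C) then releases the regiodefined lithium dienolate F3, and PhNTf2 triflates it on oxygen to give 7, where the route is rejoined.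

**Further compounds**

F1 | step 11 | (3S,4S,5S)-3-methyl-4-[2-(2-methyloxiran-2-yl)ethyl]-5-dienyloxolan-2-one (both epoxide epimers) | C=C(CCC=C(C)C)[C@H]1CC(=C(C)C=C1)[C@H]1OC(=O)[C@@H](C)[C@@H]1CCC2(C)CO2
F2 | step 4 | trimethyl{[(5S)-2-methyl-5-(6-methylhepta-1,5-dien-2-yl)cyclohexa-1,3-dien-1-yl]oxy}silane | C=C(CCC=C(C)C)[C@H]1CC(O[Si](C)(C)C)=C(C)C=C1
F3 | step 4 | lithium (5S)-2-methyl-5-(6-methylhepta-1,5-dien-2-yl)cyclohexa-1,3-dien-1-olate | C=C(CCC=C(C)C)[C@H]1CC(O[Li])=C(C)C=C1
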